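The pitfall is to treat the complex with one exchanged as a yield that climbs with the incoming ligand.

| setting | elm | ash | flask |
|---|---|---|---|
| starting complex | 0.42 M | 0.42 M | 0.42 M |
| incoming ligand | 0.47 equiv | 1 equiv | 0.700 equiv |
| leaving ligand | 0.50 equiv (fed, over 20 h) | 0.50 equiv (fed, over 20 h) | 0.500 equiv (fed, over 20 h) |
| remark | run made earlier; the fed solution adds 0.25 times the starting volume | run made earlier; the fed solution adds 0.25 times the starting volume | the fed solution adds 0.25 times the starting volume |
| time |  |  | 15 d |

| run | time / d | complex with one exchanged / % | complex with two exchanged / % |
|---|---|---|---|
| elm | 4.00 | 6.1 | 14.9 |
| elm | 8.00 | 5.0 | 14.7 |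
| elm | 10.0 | 6.0 | 15.2 |
| elm | 15.0 | 5.6 | 15.0 |
| elm | 20.0 | 5.5 | 14.5 |
| ash | 1.25 | 8.2 | 25.9 |
| ash | 2.50 | 7.8 | 29.3 |
| ash | 5.00 | 5.8 | 29.4 |
| ash | 10.0 | 6.3 | 29.2 |
| ash | 20.0 | 6.9 | 29.8 |

(scatter of a reading: 0.5 percentage points)

- which holds at 15 d: what has brought the reaction to rest, or that it has not come to rest (the incoming ligand has run out first / it is still moving / forward and back rates have come level / all of the starting complex has reacted)
- how much complex with one exchanged there is at 15 d, in percent of the starting complex charged
- how much complex with two exchanged there is at 15 d, in percent of the starting complex charged

- charges are per starting volume, the dose included; the dosed solution carries all of it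
- the reaction counts as stopped when no species that holds the starting complex changes by six tenths of a point or more over the second half of the time

Turn the time first. By hand, you would expect more product the longer you wait, but elm reads the same within scatter from 4.00 d on, and ash from 5.00 d on. I therefore expect the flask to be at rest by 15 d, with forward and back rates level.

Next comes the leaving ligand. By hand, it pushes each exchange back, but it cannot be judged from these runs, since the flask has the charge and feed of both. The feed also ends sooner than the first reading of either run.

Last comes the incoming ligand. By hand, more should lift both complexes. Going from elm to ash about doubles it, and the complex with two exchanged goes from 14.9% to 29.5%. The complex with one exchanged goes from 5.64% to 6.33%, taking means over the flat readings.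

If each step swaps one ligand, dividing the first balance at rest by the second cancels both free ligands. Take the square of the complex with one exchanged over the product of the starting complex and the complex with two exchanged, with the starting complex read as what the two measured complexes leave, a reckoning that counts no further form. It stands at 0.0269 in elm and 0.0212 in ash, mean 0.0241. This sharing ratio is a comproportionation constant. Two equal, independent places would give 4, and the readings are less than that, so you should expect a small middle complex.

For the flask, I interpolate the complex with two exchanged to 21.2%, and the ratio then gives 6.09% of the complex with one exchanged.

The forecast says forward and back rates have come level, with 6% and 21.6%: “Both runs are flat by about 4–5 d, so the flask should be at rest by 15 d.”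

The flask gives forward and back rates have come level, with 6.28% and 21.4%.

    starting complex + incoming ligand ⇌ leaving ligand + complex with one exchanged (K = 1.50, k = 0.953 L mol⁻¹ h⁻¹)
    complex with one exchanged + incoming ligand ⇌ leaving ligand + complex with two exchanged (K = 55.0, k = 0.945 L mol⁻¹ h⁻¹)
    complex with two exchanged + incoming ligand ⇌ leaving ligand + complex with three exchanged (K = 3.51, k = 1.53 L mol⁻¹ h⁻¹)

The flask keeps 68% of its starting complex, so the sharing ratio returns 5.92% of the complex with one exchanged, against 6.28% found. The return of leaving ligand and the complex with one exchanged to starting complex and incoming ligand is the largest single effect on how far this flask's starting complex goes: the flask converts 32.3% of it, and with that return taken away 64.0%, which makes up 47% of what is missing. The neighbour charged with 2.80 equiv of incoming ligand ends with 9.90% of starting complex and 47.0% of the complex with two exchanged. There the ratio returns 3.35% of the complex with one exchanged, and the neighbour holds 3.56%.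

The numbers in the tables were generated by integration with made-up constants; scatter was added.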